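**Strategy.** Everything rests on cutting the C1–Cα and Cβ–C1′ bonds of the ethano bridge that joins ring A (the central, pentasubstituted ring) to ring B (the 3-hydroxyphenyl ring), read back as an alkyne. With oxygen in place of carbon at C1, ring A is a 4,6-dibenzylated 5-methoxyresorcinol bisected by a mirror plane through C3 and C6, so its two free oxygens (C1, C5) are interchangeable and either can become the triflate. The key step exploits this phenol-derived C1 of ring A: one flask joins the aryl triflate, trimethylsilylacetylene and 1-benzyloxy-3-iodobenzene through two successive Sonogashira couplings. The precursor is the fully benzyl-protected mono-triflate of that resorcinol, made from phloroglucinol.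

Key step: step 7

Remark on numbering: in ring A, C1 carries the bridge, C2 and C4 the 4-hydroxybenzyl groups, C3 the OMe, C5 the OH and C6 a hydrogen.
Remark on starting materials: 1-benzyloxy-3-iodobenzene and 4-benzyloxybenzyl chloride are taken to be catalogue compounds.

Step 1
Reactants: 1 phloroglucinol; 2 4-benzyloxybenzyl chloride (2.0 equiv)
Product: 3 2,4-bis(4-benzyloxybenzyl)benzene-1,3,5-triol
Conditions: ZnCl2 (10 mol %), 1,4-dioxane, 40 °C; mono-benzylated material re-subjected
Reagents that add atoms: none
Why: Friedel–Crafts benzylation, in which the 4-alkoxybenzyl cation released from 2 attacks the very electron-rich triol at carbon; the three ring positions are equivalent, so two alkylations can only give the 2,4-pattern and the degree of alkylation is set by stoichiometry.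

Step 2
Reactants: 3 2,4-bis(4-benzyloxybenzyl)benzene-1,3,5-triol
Product: 4 2,6-bis(4-benzyloxybenzyl)-3,5-bis(triisopropylsilyloxy)phenol
Conditions: TIPSCl (2.2 equiv), imidazole, DMF, 0 °C to rt
Reagents that add atoms: triisopropylsilyl chloride, CC(C)[Si](Cl)(C(C)C)C(C)C
Why: Phenol silylation in which the bulky silyl chloride should take only the two outer hydroxyls (one ortho benzyl each) and leave the central hydroxyl, which is shielded by two ortho benzyl groups.

Step 3
Reactants: 4 2,6-bis(4-benzyloxybenzyl)-3,5-bis(triisopropylsilyloxy)phenol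
Product: 5 1,5-bis(triisopropylsilyloxy)-2,4-bis(4-benzyloxybenzyl)-3-methoxybenzene
Conditions: MeI, K2CO3, acetone, 50 °C
Reagents that add atoms: iodomethane, CI
Why: Williamson ether synthesis on the only free phenol; iodomethane is small enough to reach the hindered phenoxide and aryl triisopropylsilyl ethers tolerate anhydrous carbonate.

Step 4
Reactants: 5 1,5-bis(triisopropylsilyloxy)-2,4-bis(4-benzyloxybenzyl)-3-methoxybenzene
Product: 6 4,6-bis(4-benzyloxybenzyl)-5-methoxybenzene-1,3-diol
Conditions: TBAF, AcOH, THF, 0 °C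
Reagents that add atoms: none
Why: Fluoride-driven desilylation of both aryl silyl ethers (strong Si–F bond), buffered with acetic acid to protect the electron-rich resorcinol; methyl and benzyl ethers are untouched.

Step 5
Reactants: 6 4,6-bis(4-benzyloxybenzyl)-5-methoxybenzene-1,3-diol
Product: 7 2,4-bis(4-benzyloxybenzyl)-5-hydroxy-3-methoxyphenyl trifluoromethanesulfonate
Conditions: PhNTf2 (1.0 equiv), Et3N, CH2Cl2, 0 °C to rt; unreacted 6 recovered and recycled
Reagents that add atoms: N-phenylbis(trifluoromethanesulfonimide), O=S(=O)(N(c1ccccc1)S(=O)(=O)C(F)(F)F)C(F)(F)F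
Why: Phenol triflation by sulfonyl transfer from a mild triflating agent; the two hydroxyls are symmetry-equivalent, so only mono versus bis must be controlled, and the first triflate lowers the nucleophilicity of the remaining phenol.

Step 6
Reactants: 7 2,4-bis(4-benzyloxybenzyl)-5-hydroxy-3-methoxyphenyl trifluoromethanesulfonate
Product: 8 5-benzyloxy-2,4-bis(4-benzyloxybenzyl)-3-methoxyphenyl trifluoromethanesulfonate
Conditions: BnBr, K2CO3, acetone, 40 °C
Reagents that add atoms: benzyl bromide, BrCc1ccccc1
Why: Williamson etherification of the remaining phenol; an aryl triflate survives weak carbonate base in acetone, and the benzyl ether matches the other protecting groups so that all fall in one final operation.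

Step 7
Reactants: 8 5-benzyloxy-2,4-bis(4-benzyloxybenzyl)-3-methoxyphenyl trifluoromethanesulfonate; 9 trimethylsilylacetylene; 10 1-benzyloxy-3-iodobenzene
Product: 13 1-benzyloxy-2,4-bis(4-benzyloxybenzyl)-5-[(3-benzyloxyphenyl)ethynyl]-3-methoxybenzene, via silylalkyne 11 (not isolated), via terminal alkyne 12 (not isolated)
Conditions: PdCl2(PPh3)2 (5 mol %), CuI (10 mol %), 9 (1.5 equiv), Et3N/DMF, 80 °C, sealed tube; N2 purge; then 10 (1.2 equiv), CsF, H2O (2 equiv), 60 °C
Reagents that add atoms: none
Why: PdCl2(PPh3)2 is reduced in the flask to zerovalent palladium, which inserts into the C1–O bond of the ring A triflate; the copper acetylide formed from 9, CuI and Et3N transmetalates to the arylpalladium species and reductive elimination gives silylalkyne 11 (the C1–Cα bond). Fluoride from CsF then strips the trimethylsilyl group to give 12, whose copper acetylide enters a second catalytic cycle that starts with oxidative addition into the C–I bond of 10 and ends with the Cβ–C1′ bond to ring B. The closest known reaction type is the sequential sila-Sonogashira protocol, in which an aryl electrophile, a silyl-capped acetylene and a second aryl halide are joined in one pot to an unsymmetrical diarylalkyne. No ring is closed and no stereocentre is created. The selectivity needed is one of sequence: the silyl cap keeps the far alkyne terminus silent during the first coupling, and 10 and CsF are added only after the triflate is consumed and surplus 9 has been purged, so each aryl electrophile meets a single alkyne terminus. In the substrate, C6–H on one flank of C1 leaves room for oxidative addition, and the benzyl and methyl ethers are inert to palladium, copper and fluoride.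

Step 8
Reactants: 13 1-benzyloxy-2,4-bis(4-benzyloxybenzyl)-5-[(3-benzyloxyphenyl)ethynyl]-3-methoxybenzene
Product: 14 bulbocodin C
Conditions: H2 (1 atm), palladium on carbon (10% Pd/C), EtOAc/MeOH, rt
Reagents that add atoms: none
Why: Heterogeneous catalytic hydrogenation should saturate the diarylalkyne to the ethano bridge and hydrogenolyse all four aryl benzyl ethers in one operation; the diarylmethane C–C bonds and the methyl ether are inert.

**Compound list**

1 | phloroglucinol (benzene-1,3,5-triol) | Oc1cc(O)cc(O)c1 | starting material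
2 | 4-benzyloxybenzyl chloride | ClCc1ccc(OCc2ccccc2)cc1 | starting material
3 | 2,4-bis(4-benzyloxybenzyl)benzene-1,3,5-triol | Oc1cc(O)c(Cc2ccc(OCc3ccccc3)cc2)c(O)c1Cc1ccc(OCc2ccccc2)cc1 | intermediate
4 | 2,6-bis(4-benzyloxybenzyl)-3,5-bis(triisopropylsilyloxy)phenol | CC(C)[Si](C(C)C)(C(C)C)Oc1cc(O[Si](C(C)C)(C(C)C)C(C)C)c(Cc2ccc(OCc3ccccc3)cc2)c(O)c1Cc1ccc(OCc2ccccc2)cc1 | intermediate
5 | 1,5-bis(triisopropylsilyloxy)-2,4-bis(4-benzyloxybenzyl)-3-methoxybenzene | CC(C)[Si](C(C)C)(C(C)C)Oc1cc(O[Si](C(C)C)(C(C)C)C(C)C)c(Cc2ccc(OCc3ccccc3)cc2)c(OC)c1Cc1ccc(OCc2ccccc2)cc1 | intermediate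
6 | 4,6-bis(4-benzyloxybenzyl)-5-methoxybenzene-1,3-diol | COc1c(Cc2ccc(OCc3ccccc3)cc2)c(O)cc(O)c1Cc1ccc(OCc2ccccc2)cc1 | intermediate
7 | 2,4-bis(4-benzyloxybenzyl)-5-hydroxy-3-methoxyphenyl trifluoromethanesulfonate | COc1c(Cc2ccc(OCc3ccccc3)cc2)c(O)cc(OS(=O)(=O)C(F)(F)F)c1Cc1ccc(OCc2ccccc2)cc1 | intermediate
8 | 5-benzyloxy-2,4-bis(4-benzyloxybenzyl)-3-methoxyphenyl trifluoromethanesulfonate | COc1c(Cc2ccc(OCc3ccccc3)cc2)c(OCc2ccccc2)cc(OS(=O)(=O)C(F)(F)F)c1Cc1ccc(OCc2ccccc2)cc1 | intermediate
9 | trimethylsilylacetylene | C#C[Si](C)(C)C | starting material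
10 | 1-benzyloxy-3-iodobenzene | Ic1cccc(OCc2ccccc2)c1 | starting material
11 | {[5-benzyloxy-2,4-bis(4-benzyloxybenzyl)-3-methoxyphenyl]ethynyl}trimethylsilane | COc1c(Cc2ccc(OCc3ccccc3)cc2)c(OCc2ccccc2)cc(C#C[Si](C)(C)C)c1Cc1ccc(OCc2ccccc2)cc1 | intermediate
12 | 1-benzyloxy-2,4-bis(4-benzyloxybenzyl)-5-ethynyl-3-methoxybenzene | COc1c(Cc2ccc(OCc3ccccc3)cc2)c(OCc2ccccc2)cc(C#C)c1Cc1ccc(OCc2ccccc2)cc1 | intermediate
13 | 1-benzyloxy-2,4-bis(4-benzyloxybenzyl)-5-[(3-benzyloxyphenyl)ethynyl]-3-methoxybenzene | COc1c(Cc2ccc(OCc3ccccc3)cc2)c(OCc2ccccc2)cc(C#Cc2cccc(OCc3ccccc3)c2)c1Cc1ccc(OCc2ccccc2)cc1 | intermediate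
14 | bulbocodin C | COc1c(Cc2ccc(O)cc2)c(O)cc(CCc2cccc(O)c2)c1Cc1ccc(O)cc1 | target

**Total step count:** 8. **Longest linear sequence:** 8 steps (1 to 14); 9 and 10 enter as purchased reagents in step 7.

**Steps most likely to fail**

1. Step 7. Oxidative addition of zerovalent palladium into the hindered, electron-rich C1–O triflate bond may be slow. An incomplete first coupling would then expose leftover triflate to hydrolysis once fluoride and water are added, and alkyne homocoupling or scrambling of the two coupling partners could follow. Fallback, setting out from 8 and 10 and returning to the route at 14: the bridge is built at the alkane level by a B-alkyl Suzuki–Miyaura coupling. Iodide 10 is vinylated with vinylboronic acid pinacol ester (PdCl2(dppf), K2CO3, dioxane/H2O) to 1-benzyloxy-3-vinylbenzene F1. Hydroboration with 9-BBN in THF gives 9-[2-(3-benzyloxyphenyl)ethyl]-9-borabicyclo[3.3.1]nonane F2. This is coupled with triflate 8 (PdCl2(dppf), K3PO4, THF/DMF/H2O, 60 °C) to 1-benzyloxy-2,4-bis(4-benzyloxybenzyl)-5-[2-(3-benzyloxyphenyl)ethyl]-3-methoxybenzene F3. Hydrogenolysis of the four benzyl ethers under the conditions of step 8 then gives 14.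

2. Step 1. Control over the degree of alkylation may be lost, giving mono- and tri-benzylated material, and the benzylic cation may condense with itself. Fallback, setting out from 1 and 2 and returning at 3: the two benzyl groups are installed by cross-coupling at positions fixed by halogenation. Phloroglucinol is converted with MOMCl and i-Pr2NEt into 1,3,5-tris(methoxymethoxy)benzene F4. Two equivalents of N-iodosuccinimide in MeCN give 2,4-diiodo-1,3,5-tris(methoxymethoxy)benzene F5. Zinc insertion into 2 (Zn dust, LiCl, THF) gives (4-benzyloxybenzyl)zinc chloride F6. A double Negishi coupling (Pd(OAc)2, SPhos, THF, 50 °C) furnishes 2,4-bis(4-benzyloxybenzyl)-1,3,5-tris(methoxymethoxy)benzene F7, and HCl in MeOH removes the three acetals to give 3.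

3. Step 5. Discrimination between first and second triflation may be poor, so that bis-triflate and unreacted diol dominate. Fallback, setting out from 6 and returning at 7: the desymmetrisation is moved from the introduction of the sulfonate to its removal. Exhaustive triflation (Tf2O, pyridine, CH2Cl2, 0 °C) gives 4,6-bis(4-benzyloxybenzyl)-5-methoxy-1,3-phenylene bis(trifluoromethanesulfonate) F8. One equivalent of Et4NOH in dioxane/H2O then cleaves a single sulfonate; the negative charge of the phenoxide formed should shield the second triflate from hydroxide, and acidification gives 7.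

**Further compounds**

F1 | step 7 | 1-benzyloxy-3-vinylbenzene | C=Cc1cccc(OCc2ccccc2)c1
F2 | step 7 | 9-[2-(3-benzyloxyphenyl)ethyl]-9-borabicyclo[3.3.1]nonane | C(Cc1cccc(OCc2ccccc2)c1)B1C2CCCC1CCC2
F3 | step 7 | 1-benzyloxy-2,4-bis(4-benzyloxybenzyl)-5-[2-(3-benzyloxyphenyl)ethyl]-3-methoxybenzene | COc1c(Cc2ccc(OCc3ccccc3)cc2)c(OCc2ccccc2)cc(CCc2cccc(OCc3ccccc3)c2)c1Cc1ccc(OCc2ccccc2)cc1
F4 | step 1 | 1,3,5-tris(methoxymethoxy)benzene | COCOc1cc(OCOC)cc(OCOC)c1
F5 | step 1 | 2,4-diiodo-1,3,5-tris(methoxymethoxy)benzene | COCOc1cc(OCOC)c(I)c(OCOC)c1I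
F6 | step 1 | (4-benzyloxybenzyl)zinc chloride | Cl[Zn]Cc1ccc(OCc2ccccc2)cc1
F7 | step 1 | 2,4-bis(4-benzyloxybenzyl)-1,3,5-tris(methoxymethoxy)benzene | COCOc1cc(OCOC)c(Cc2ccc(OCc3ccccc3)cc2)c(OCOC)c1Cc1ccc(OCc2ccccc2)cc1
F8 | step 5 | 4,6-bis(4-benzyloxybenzyl)-5-methoxy-1,3-phenylene bis(trifluoromethanesulfonate) | COc1c(Cc2ccc(OCc3ccccc3)cc2)c(OS(=O)(=O)C(F)(F)F)cc(OS(=O)(=O)C(F)(F)F)c1Cc1ccc(OCc2ccccc2)cc1
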